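**Retrosynthetic overview**

1. The target is 2α,6α,19-trihydroxylabda-8,13-dien-15,16-olide; the last disconnection is C11–C12, the central σ-bond of the 1,5-diene C8=C9–C11–C12–C13=C14. C11 is allylic to the tetrasubstituted ring-B alkene and C12 is the vinylogous γ-carbon of the butenolide ring (O–C15(=O)–C14=C13–C16), which is the feature that makes the key step possible.
2. Key union: the C8–C9–C11 allyl cation from bromide 21 is captured at C11 by the exocyclic γ-carbon of silyl dienolate 27, which creates the conjugated butenolide in the same event.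
3. Ring B is closed by a Diels–Alder reaction of a ring-A vinylcyclohexene (C10=C5–C6=C7) with methyl but-2-ynoate (C8, C9, C11, C17). This sets C10 and delivers C8=C9 and C5=C6; hydroboration of C5=C6 then sets 5α-H and 6α-OH.
4. Ring A comes from 2-methoxy-3-methylbenzoic acid by auxiliary-controlled Birch reductive methylation (C4) and hydroboration (C2); the C5 lactone comes from methallyl alcohol and CO2.
5. Ring order: ring A (from the arene), ring B (cycloaddition), preformed lactone ring joined last.

Key step: step 15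

Assumption: the Birch reductive methylation of the (S)-prolinol-ether benzamide is taken to give the quaternary centre as drawn for 6; if the opposite sense were found, the (R)-auxiliary would be used with no other change.

Convention: labdane numbering is used for all intermediates; α is the face opposite the C20 methyl; TBS = tert-butyldimethylsilyl.

**Route**

Step 1
Reactants: 1 2-methoxy-3-methylbenzoic acid; 2 (S)-2-(methoxymethyl)pyrrolidine
Product: 4 [(2S)-2-(methoxymethyl)pyrrolidin-1-yl](2-methoxy-3-methylphenyl)methanone, via 2-methoxy-3-methylbenzoyl chloride 3 (not isolated)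
Conditions: (COCl)2, DMF (cat.), CH2Cl2, 0 °C to rt; then 2, Et3N, CH2Cl2, 0 °C to rt
Reagents that add atoms: none
Why: Amide formation through the acid chloride (N-acylation) should proceed without touching the non-epimerisable stereocentre of the amine.

Step 2
Reactants: 4 the benzamide
Product: 6 [(1S)-2-methoxy-1,3-dimethylcyclohexa-2,5-dien-1-yl][(2S)-2-(methoxymethyl)pyrrolidin-1-yl]methanone, via potassium amide enolate 5 (not isolated)
Conditions: K, NH3(l)/THF, t-BuOH (1 equiv), −78 °C; piperylene; then MeI, −78 °C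
Reagents that add atoms: iodomethane (CI)
Why: Asymmetric Birch reduction–alkylation: the arene is reduced to amide enolate 5 (protonation para to the carboxamide), and its potassium chelate with the auxiliary ether oxygen leaves one face open to iodomethane, which sets the C4 quaternary centre.

Step 3
Reactants: 6 the cyclohexadiene amide
Product: 8 [(1S,5R)-5-hydroxy-2-methoxy-1,3-dimethylcyclohex-2-en-1-yl][(2S)-2-(methoxymethyl)pyrrolidin-1-yl]methanone, via B-alkyl-9-BBN adduct 7 (not isolated)
Conditions: 9-BBN, THF, rt; then NaOH aq., H2O2, 0 °C to rt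
Reagents that add atoms: hydrogen peroxide (OO)
Why: Hydroboration–oxidation: 9-BBN should ignore the tetrasubstituted enol ether, place boron on the alkene carbon remote from the quaternary centre and approach the flat ring anti to the bulky tertiary carboxamide, which sets the C2 carbinol trans to the carboxamide (retention on oxidation).

Step 4
Reactants: 8 the hydroxy amide
Product: 10 (2R,4R)-4-hydroxy-2-(hydroxymethyl)-2,6-dimethylcyclohexan-1-one (C6 epimers), via enol ether diol 9 (not isolated)
Conditions: LiNH2BH3 (from BH3·NH3 and LDA), THF, 0 °C to rt; then 2 M HCl, THF, rt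
Reagents that add atoms: water (O)
Why: Lithium amidotrihydroborate reduction of the hindered tertiary amide to the primary alcohol releases the auxiliary, and the acidic quench hydrolyses the enol ether to the ketone; C4 has no α-hydrogen and cannot epimerise, and the C10 epimers converge in step 6.

Step 5
Reactants: 10 the keto diol
Product: 11 (2R,4R)-4-(tert-butyldimethylsilyloxy)-2-[(tert-butyldimethylsilyloxy)methyl]-2,6-dimethylcyclohexan-1-one (C6 epimers)
Conditions: TBSCl, imidazole, DMF, 40 °C
Reagents that add atoms: tert-butyldimethylsilyl chloride (CC(C)(C)[Si](C)(C)Cl)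
Why: Silyl ether formation on both hydroxyl groups blocks retro-aldol loss of formaldehyde in the basic steps that follow and changes no stereocentre.

Step 6
Reactants: 11 the bis-silyl ketone
Product: 13 (4R,6R)-4-(tert-butyldimethylsilyloxy)-6-[(tert-butyldimethylsilyloxy)methyl]-2,6-dimethylcyclohex-1-en-1-yl trifluoromethanesulfonate, via potassium enolate 12 (not isolated)
Conditions: KHMDS, THF, −78 °C; then PhNTf2, −78 to 0 °C
Reagents that add atoms: N-phenylbis(trifluoromethanesulfonimide) (O=S(=O)(N(c1ccccc1)S(=O)(=O)C(F)(F)F)C(F)(F)F)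
Why: Enol triflate formation: deprotonation at the only enolisable position (C10) and O-sulfonylation give the tetrasubstituted vinyl triflate and erase the C10 stereocentre.

Step 7
Reactants: 13 the vinyl triflate
Product: 14 (3S,5R)-5-(tert-butyldimethylsilyloxy)-3-[(tert-butyldimethylsilyloxy)methyl]-1,3-dimethyl-2-vinylcyclohex-1-ene
Conditions: tributyl(vinyl)stannane, Pd(PPh3)4 (cat.), LiCl, THF, 65 °C
Reagents that add atoms: tributyl(vinyl)stannane (C=C[Sn](CCCC)(CCCC)CCCC)
Why: Stille coupling of the hindered vinyl triflate should give the 1-vinylcyclohexene diene (C10=C5–C6=C7) with the stereocentres untouched.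

Step 8
Reactants: 14 the diene; 15 methyl but-2-ynoate
Product: 16 methyl 2α,19-bis(tert-butyldimethylsilyloxy)-12,13,14,15,16-pentanorlabda-5,8-dien-11-oate
Conditions: 15 (5 equiv), BHT (cat.), CH2Cl2, 13 kbar, 40 °C
Reagents that add atoms: none
Why: Diels–Alder reaction driven by pressure (strongly negative activation volume): the unsubstituted diene terminus C7 bonds to the β-carbon of the ynoate, so the methyl ends on C8 and the ester carbon on C9, and the dienophile approaches anti to the pseudoaxial C4 silyloxymethyl group (ring-A half-chair fixed by the equatorial C2 silyl ether), which sets C10 with its methyl cis to C19.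

Step 9
Reactants: 16 the dienoate
Product: 18 methyl 2α,19-bis(tert-butyldimethylsilyloxy)-6α-hydroxy-12,13,14,15,16-pentanorlabd-8-en-11-oate, via 6α-borane adduct 17 (not isolated)
Conditions: BH3·THF, THF, 0 °C to rt; then NaOH aq., H2O2, 0 °C
Reagents that add atoms: hydrogen peroxide (OO)
Why: Hydroboration–oxidation: borane should add syn to the trisubstituted C5=C6 bond from the α-face, opposite the C20 methyl and the axial C19 group, with boron on C6, which sets 5α-H (trans ring fusion) and 6α-OH; the tetrasubstituted, ester-conjugated C8=C9 bond should not react.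

Step 10
Reactants: 18 the hydroxy ester
Product: 19 methyl 2α,6α,19-tris(tert-butyldimethylsilyloxy)-12,13,14,15,16-pentanorlabd-8-en-11-oate
Conditions: TBSOTf, 2,6-lutidine, CH2Cl2, 0 °C
Reagents that add atoms: tert-butyldimethylsilyl trifluoromethanesulfonate (CC(C)(C)[Si](C)(C)OS(=O)(=O)C(F)(F)F)
Why: Silyl ether formation with the reactive triflate should protect the hindered equatorial 6α-hydroxyl while C11 is still masked as the ester.

Step 11
Reactants: 19 the tris-silyl ester
Product: 20 2α,6α,19-tris(tert-butyldimethylsilyloxy)-12,13,14,15,16-pentanorlabd-8-en-11-ol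
Conditions: DIBAL-H, CH2Cl2, −78 to 0 °C; sodium potassium tartrate aq.
Reagents that add atoms: none
Why: Hydride (1,2-) reduction of the hindered enoate should give the primary allylic alcohol without touching the silyl ethers or any stereocentre.

Step 12
Reactants: 20 the allylic alcohol
Product: 21 11-bromo-2α,6α,19-tris(tert-butyldimethylsilyloxy)-12,13,14,15,16-pentanorlabd-8-ene
Conditions: CBr4, PPh3, 2,6-lutidine, CH2Cl2, −20 °C; used crude
Reagents that add atoms: carbon tetrabromide (BrC(Br)(Br)Br)
Why: Appel reaction: SN2 displacement at primary C11 should give the allylic bromide without transposition, because the alternative tertiary C8 bromide is sterically and thermodynamically disfavoured.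

Step 13
Reactants: 22 2-methylprop-2-en-1-ol (methallyl alcohol)
Product: 25 4-methylenedihydrofuran-2(3H)-one, via dilithiated methallyl alcohol 23 (not isolated), via 3-(hydroxymethyl)but-3-enoic acid 24 (not isolated)
Conditions: n-BuLi (2.2 equiv), TMEDA, Et2O, 0 °C to rt; CO2, −78 °C; then 2 M HCl, rt
Reagents that add atoms: carbon dioxide (O=C=O)
Why: Allylic deprotonation of the lithium alkoxide gives dianion 23, which is carboxylated at carbon, and acidification lactonises γ-hydroxy acid 24 (dianion carboxylation–lactonisation) to the β-methylene lactone.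

Step 14
Reactants: 25 the β-methylene lactone
Product: 27 tert-butyldimethyl[(4-methylene-4,5-dihydrofuran-2-yl)oxy]silane, via lithium dienolate 26 (not isolated)
Conditions: LDA, THF, −78 °C (lactone added to the base); TBSCl, HMPA, −78 to 0 °C; used crude
Reagents that add atoms: tert-butyldimethylsilyl chloride (CC(C)(C)[Si](C)(C)Cl)
Why: Kinetic deprotonation at C14 (α to the carbonyl and allylic) followed by O-silylation gives the cross-conjugated silyl ketene acetal, and keeping base in excess prevents equilibration to the aromatic 2-oxyfuran.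

Step 15
Reactants: 21 the allylic bromide; 27 the silyl dienolate
Product: 28 2α,6α,19-tris(tert-butyldimethylsilyloxy)labda-8,13-dien-15,16-olide
Conditions: 27 (2 equiv), AgOCOCF3 (1.2 equiv), CH2Cl2, −78 to −40 °C; NaHCO3 aq.
Reagents that add atoms: none
Why: Silver(I) abstracts bromide from 21 to give the 1,1,2-trisubstituted allyl cation spanning C8–C9–C11 as a contact ion pair, which is captured by the exocyclic γ-carbon (C12) of silyl dienolate 27; the resulting 2-silyloxy oxocarbenium ion gives up its silyl group to trifluoroacetate, so the C13=C14 bond and the lactone carbonyl of the butenolide appear in the same event. The closest known reaction type is the vinylogous Mukaiyama-type γ-alkylation of 2-silyloxyfurans and other O-silyl dienolates by SN1-active allylic halides under silver or zinc halide promotion. No ring is closed and no stereocentre is formed; the five stereocentres of 21 are remote from the cation and should stay untouched. Attack at primary C11 and not at C8 is secured by C8 being fully substituted and flanked by the ring, which also leaves the double bond at the preferred tetrasubstituted C8=C9 position. Reaction of the dienolate at C12 and not at C14 is the normal γ-preference of silyl dienolates toward cationic electrophiles, reinforced because C12 is an unhindered CH2 terminus whose attack gives the conjugated butenolide. The deconjugated 4-methylene lactone is what makes C12 nucleophilic at all, since enolisation of 4-methylbutenolide itself would give the aromatic 2-oxyfuran that reacts at C16.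

Step 16
Reactants: 28 the tris-silyl ether
Product: 29 2α,6α,19-trihydroxylabda-8,13-dien-15,16-olide (target)
Conditions: HF·pyridine, pyridine, THF, 0 °C to rt
Reagents that add atoms: none
Why: Fluoride-mediated cleavage of the three silyl ethers (desilylation) in a buffered acidic medium should leave the butenolide, the tetrasubstituted alkene and all stereocentres intact.

**Compound list**

1 | 2-methoxy-3-methylbenzoic acid | COc1c(C)cccc1C(=O)O | starting material
2 | (S)-2-(methoxymethyl)pyrrolidine | COC[C@@H]1CCCN1 | starting material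
3 | 2-methoxy-3-methylbenzoyl chloride | COc1c(C)cccc1C(Cl)=O | intermediate
4 | [(2S)-2-(methoxymethyl)pyrrolidin-1-yl](2-methoxy-3-methylphenyl)methanone | COC[C@@H]1CCCN1C(=O)c1cccc(C)c1OC | intermediate
5 | potassium amide enolate of the 1,4-dihydroarene | CC1=C(OC)C(=C([O-])N2CCC[C@H]2COC)C=CC1.[K+] | intermediate
6 | [(1S)-2-methoxy-1,3-dimethylcyclohexa-2,5-dien-1-yl][(2S)-2-(methoxymethyl)pyrrolidin-1-yl]methanone | CC1=C(OC)[C@@](C)(C(=O)N2CCC[C@H]2COC)C=CC1 | intermediate
7 | B-alkyl-9-BBN adduct of 6 (boron on labdane C2, α) | CC1=C(OC)[C@@](C)(C(=O)N2CCC[C@H]2COC)C[C@H](B2C3CCCC2CCC3)C1 | intermediate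
8 | [(1S,5R)-5-hydroxy-2-methoxy-1,3-dimethylcyclohex-2-en-1-yl][(2S)-2-(methoxymethyl)pyrrolidin-1-yl]methanone | CC1=C(OC)[C@@](C)(C(=O)N2CCC[C@H]2COC)C[C@H](O)C1 | intermediate
9 | (1R,5R)-5-(hydroxymethyl)-4-methoxy-3,5-dimethylcyclohex-3-en-1-ol | CC1=C(OC)[C@@](C)(CO)C[C@H](O)C1 | intermediate
10 | (2R,4R)-4-hydroxy-2-(hydroxymethyl)-2,6-dimethylcyclohexan-1-one (C6 epimers) | CC1C(=O)[C@@](C)(CO)C[C@H](O)C1 | intermediate
11 | (2R,4R)-4-(TBS-oxy)-2-[(TBS-oxy)methyl]-2,6-dimethylcyclohexan-1-one (C6 epimers) | CC1C(=O)[C@@](C)(CO[Si](C)(C)C(C)(C)C)C[C@H](O[Si](C)(C)C(C)(C)C)C1 | intermediate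
12 | potassium enolate of 11 | CC1=C([O-])[C@@](C)(CO[Si](C)(C)C(C)(C)C)C[C@H](O[Si](C)(C)C(C)(C)C)C1.[K+] | intermediate
13 | (4R,6R)-4-(TBS-oxy)-6-[(TBS-oxy)methyl]-2,6-dimethylcyclohex-1-en-1-yl trifluoromethanesulfonate | CC1=C(OS(=O)(=O)C(F)(F)F)[C@@](C)(CO[Si](C)(C)C(C)(C)C)C[C@H](O[Si](C)(C)C(C)(C)C)C1 | intermediate
14 | (3S,5R)-5-(TBS-oxy)-3-[(TBS-oxy)methyl]-1,3-dimethyl-2-vinylcyclohex-1-ene | CC1=C(C=C)[C@@](C)(CO[Si](C)(C)C(C)(C)C)C[C@H](O[Si](C)(C)C(C)(C)C)C1 | intermediate
15 | methyl but-2-ynoate | CC#CC(=O)OC | starting material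
16 | methyl 2α,19-bis(TBS-oxy)-12,13,14,15,16-pentanorlabda-5,8-dien-11-oate | CC1=C(C(=O)OC)[C@@]2(C)C[C@@H](O[Si](C)(C)C(C)(C)C)C[C@](C)(CO[Si](C)(C)C(C)(C)C)C2=CC1 | intermediate
17 | 6α-borane adduct of 16 (5α-H) | CC1=C(C(=O)OC)[C@@]2(C)C[C@@H](O[Si](C)(C)C(C)(C)C)C[C@](C)(CO[Si](C)(C)C(C)(C)C)[C@@H]2[C@@H](B)C1 | intermediate
18 | methyl 2α,19-bis(TBS-oxy)-6α-hydroxy-12,13,14,15,16-pentanorlabd-8-en-11-oate | CC1=C(C(=O)OC)[C@@]2(C)C[C@@H](O[Si](C)(C)C(C)(C)C)C[C@](C)(CO[Si](C)(C)C(C)(C)C)[C@@H]2[C@@H](O)C1 | intermediate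
19 | methyl 2α,6α,19-tris(TBS-oxy)-12,13,14,15,16-pentanorlabd-8-en-11-oate | CC1=C(C(=O)OC)[C@@]2(C)C[C@@H](O[Si](C)(C)C(C)(C)C)C[C@](C)(CO[Si](C)(C)C(C)(C)C)[C@@H]2[C@@H](O[Si](C)(C)C(C)(C)C)C1 | intermediate
20 | 2α,6α,19-tris(TBS-oxy)-12,13,14,15,16-pentanorlabd-8-en-11-ol | CC1=C(CO)[C@@]2(C)C[C@@H](O[Si](C)(C)C(C)(C)C)C[C@](C)(CO[Si](C)(C)C(C)(C)C)[C@@H]2[C@@H](O[Si](C)(C)C(C)(C)C)C1 | intermediate
21 | 11-bromo-2α,6α,19-tris(TBS-oxy)-12,13,14,15,16-pentanorlabd-8-ene | CC1=C(CBr)[C@@]2(C)C[C@@H](O[Si](C)(C)C(C)(C)C)C[C@](C)(CO[Si](C)(C)C(C)(C)C)[C@@H]2[C@@H](O[Si](C)(C)C(C)(C)C)C1 | intermediate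
22 | 2-methylprop-2-en-1-ol | C=C(C)CO | starting material
23 | dilithiated methallyl alcohol | [Li]CC(=C)CO[Li] | intermediate
24 | 3-(hydroxymethyl)but-3-enoic acid | C=C(CO)CC(=O)O | intermediate
25 | 4-methylenedihydrofuran-2(3H)-one | C=C1COC(=O)C1 | intermediate
26 | lithium dienolate of 25 | C=C1COC(O[Li])=C1 | intermediate
27 | tert-butyldimethyl[(4-methylene-4,5-dihydrofuran-2-yl)oxy]silane | C=C1COC(O[Si](C)(C)C(C)(C)C)=C1 | intermediate
28 | 2α,6α,19-tris(TBS-oxy)labda-8,13-dien-15,16-olide | CC1=C(CCC2=CC(=O)OC2)[C@@]2(C)C[C@@H](O[Si](C)(C)C(C)(C)C)C[C@](C)(CO[Si](C)(C)C(C)(C)C)[C@@H]2[C@@H](O[Si](C)(C)C(C)(C)C)C1 | intermediate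
29 | 2α,6α,19-trihydroxylabda-8,13-dien-15,16-olide | CC1=C(CCC2=CC(=O)OC2)[C@@]2(C)C[C@@H](O)C[C@](C)(CO)[C@@H]2[C@@H](O)C1 | target

**Step count and risks**

Total steps: 16. Longest linear sequence: 14 (steps 1–12, 15, 16); the lactone branch is steps 13–14.

Steps most likely to fail:

Step 8. The doubly hindered diene may not reach the s-cis geometry before a 1,5-hydrogen shift or dienophile oligomerisation takes over, or the dienophile may add to the β-face. The fallback sets out from 14 and returns at 16. A Lewis-acid-catalysed Diels–Alder reaction of 14 with but-2-ynal (Me2AlCl, CH2Cl2, −78 °C), in which LUMO lowering replaces pressure, should give 2α,19-bis(TBS-oxy)-12,13,14,15,16-pentanorlabda-5,8-dien-11-al F3. Pinnick oxidation (NaClO2, NaH2PO4, 2-methylbut-2-ene) should then give the corresponding 11-oic acid F4, and methylation with trimethylsilyldiazomethane in toluene/methanol returns ester 16.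

Step 15. After ionisation, the cation may lose a proton from C7 or C17 (elimination), or the dienolate may be captured at its α-carbon C14 instead of C12. The fallback sets out from 21 and returns at 28. SN2 alkylation of dilithiated methallyl alcohol 23 by bromide 21 (THF, −78 °C) should give the 2-substituted allylic alcohol 2α,6α,19-tris(TBS-oxy)-14,15-dinorlabda-8,13(16)-dien-16-ol F5. Acylation with acryloyl chloride/Et3N gives its acrylate F6, and ring-closing metathesis (second-generation ruthenium benzylidene catalyst, CH2Cl2, 40 °C) closes the butenolide to 28.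

Step 3. Facial selectivity may be poor if the borane is delivered syn to the carboxamide, giving the C2 epimer. The fallback sets out from 6 and returns at 8. The hydroboration is run as before and the epimeric (1S,5S)-alcohol F1 is inverted by a Mitsunobu reaction with 4-nitrobenzoic acid (PPh3, DIAD, THF) to the (5R)-4-nitrobenzoate F2; methanolysis (K2CO3, MeOH) then gives 8.

Further compounds
F1 | step 3 | [(1S,5S)-5-hydroxy-2-methoxy-1,3-dimethylcyclohex-2-en-1-yl][(2S)-2-(methoxymethyl)pyrrolidin-1-yl]methanone | CC1=C(OC)[C@@](C)(C(=O)N2CCC[C@H]2COC)C[C@@H](O)C1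
F2 | step 3 | (1R,5S)-4-methoxy-3,5-dimethyl-5-{[(2S)-2-(methoxymethyl)pyrrolidin-1-yl]carbonyl}cyclohex-3-en-1-yl 4-nitrobenzoate | CC1=C(OC)[C@@](C)(C(=O)N2CCC[C@H]2COC)C[C@H](OC(=O)c2ccc(cc2)[N+](=O)[O-])C1
F3 | step 8 | 2α,19-bis(TBS-oxy)-12,13,14,15,16-pentanorlabda-5,8-dien-11-al | CC1=C(C=O)[C@@]2(C)C[C@@H](O[Si](C)(C)C(C)(C)C)C[C@](C)(CO[Si](C)(C)C(C)(C)C)C2=CC1
F4 | step 8 | 2α,19-bis(TBS-oxy)-12,13,14,15,16-pentanorlabda-5,8-dien-11-oic acid | CC1=C(C(=O)O)[C@@]2(C)C[C@@H](O[Si](C)(C)C(C)(C)C)C[C@](C)(CO[Si](C)(C)C(C)(C)C)C2=CC1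
F5 | step 15 | 2α,6α,19-tris(TBS-oxy)-14,15-dinorlabda-8,13(16)-dien-16-ol (2-substituted allylic alcohol) | CC1=C(CCC(=C)CO)[C@@]2(C)C[C@@H](O[Si](C)(C)C(C)(C)C)C[C@](C)(CO[Si](C)(C)C(C)(C)C)[C@@H]2[C@@H](O[Si](C)(C)C(C)(C)C)C1
F6 | step 15 | acrylate ester of F5 | CC1=C(CCC(=C)COC(=O)C=C)[C@@]2(C)C[C@@H](O[Si](C)(C)C(C)(C)C)C[C@](C)(CO[Si](C)(C)C(C)(C)C)[C@@H]2[C@@H](O[Si](C)(C)C(C)(C)C)C1
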